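The earlier runs and the new flask are calculated on assumed constants.

66.6% of the charge has become target after 5.0 min in the beta run, and 66.2% in the zeta run, which starts from half as much starting material. What is that near-equality worth for the alpha run, charged like the beta run and left for 10 min?

| flask | starting material | time |
|---|---|---|
| beta | 300 mM |  |
| eta | 180 mM |  |
| zeta | 150 mM |  |
| alpha | 300 mM | 10 min |

| run | time / min | [target] / mM |
|---|---|---|
| beta run | 0.62 | 54.5 |
| beta run | 1.2 | 93.2 |
| beta run | 1.9 | 129.0 |
| beta run | 2.5 | 154.0 |
| beta run | 3.1 | 168.4 |
| beta run | 3.8 | 183.1 |
| beta run | 4.4 | 193.1 |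
| beta run | 5.0 | 199.9 |
| eta run | 0.62 | 31.6 |
| eta run | 1.2 | 54.5 |
| eta run | 1.9 | 77.1 |
| eta run | 2.5 | 90.9 |
| eta run | 3.1 | 100.2 |
| eta run | 3.8 | 109.3 |
| eta run | 4.4 | 111.7 |
| eta run | 5.0 | 116.6 |
| zeta run | 0.62 | 25.7 |
| zeta run | 1.2 | 46.6 |
| zeta run | 1.9 | 64.8 |
| zeta run | 2.5 | 76.0 |
| zeta run | 3.1 | 84.9 |
| zeta run | 3.8 | 90.9 |
| zeta run | 4.4 | 94.6 |
| zeta run | 5.0 | 99.3 |

(readings scatter by 0.9 mM)

- apparent order in [starting material] of the starting rate, round the charge of the beta run (the rate where two percent of its starting material have turned into target) (one fixed amount of target, the same in the runs compared)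
- target in the alpha run at 10 min, as a share of the starting material charged

- Overall: starting material -> target.
- Constant volume, constant temperature.
- An order is taken over about fifteen percent of the charge, up and down.

Dividing the rate of one run by the rate of another at the same share takes time out of the question. Since these shares match at matching times, a ratio of two c(target) readings stands for that ratio of rates. The last readings of the beta and zeta runs give 1.01 for the logarithm of the ratio of rates over the logarithm of the ratio of charges, which I call the charge exponent; the usual term is apparent order. The beta and zeta runs end about level, since the rate of each follows its charge. So I expect the eta run, at equal share, to have 0.597 of the beta rate, and the alpha run to follow the beta curve. The exponent says nothing of how that curve goes on after 5.0 min.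

The forecast gives 1.02 for the order and 73% for the alpha run, on the ground that “Rate against conversion is roughly linear”.

    starting material → target (0.3246 min⁻¹)
    starting material + target → 2 target (0.1800 L mol⁻¹ min⁻¹)
    starting material → decomposed substrate (0.06360 min⁻¹)
    target → decomposed product (0.03294 min⁻¹)

The alpha run gives order 1.0 and 64.7% of its charge as target at 10 min, less than the last beta reading of 66.6%. Carried to the eta run, the exponent turns the beta rate of 95 mM min⁻¹, taken at one fixed amount of target, into 56.8 mM min⁻¹, where the eta run shows 56 mM min⁻¹. The alpha run stands where it does mainly because target passes into decomposed product. That step is not the reason for the order, which stays at 1.0 without it, but without it the alpha run reaches 83.3%.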